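## Retrosynthetic overview

1. Target 20 ⇐ α-face epoxidation of alkene 19; the acetate and veratrate come from acylations, and the C2 and C6 carbinols from ketone reductions directed by the 4β-hydroxyl.
2. Seven-membered ring (C1–C10 bond, C1 quaternary centre, C6 ketone, C8=C9 alkene) ⇐ photocatalytic ring opening / 7-endo radical cyclisation of alkenyl siloxycyclopropane 10.
3. 10 ⇐ cyclopropanation of the silyl dienol ether of ketone 8 ⇐ crotylation and oxidation of ring-A enal 5.
4. 5 ⇐ ozonolysis / aldol ring contraction of acetonide 3 ⇐ allylic hydroxylation of (S)-terpinen-4-ol 1, which supplies C4, the only bought stereocentre.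
5. Ring order: the five-membered ring A is cut out of the terpene six-membered ring first; the seven-membered ring is closed in the photochemical step.

Assumption: (S)-(+)-terpinen-4-ol is used enantiopure (commercial material of lower ee is enriched first).

Numbering: daucane numbering of the target is used for all bicyclic compounds (C1 angular-methyl ring-fusion carbon, C2, C3, C4 isopropyl carbinol, C5 ring-fusion CH, C6–C10 seven-membered ring with methyl on C8); β is the face of the C1 methyl. "Ring-A alkenyl" means the 3,3,7-trimethyl-5-(propan-2-yl)-2,4-dioxabicyclo[3.2.1]oct-6-en-6-yl group of 5.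

## Route

Step 1
Reactants: 1 (S)-(+)-terpinen-4-ol
Product: 2 (1R,5R)-2-methyl-5-(propan-2-yl)cyclohex-2-ene-1,5-diol
Conditions: SeO2 (0.3 equiv), t-BuOOH (2 equiv), CH2Cl2, 0 → 25 °C
Reagents that add atoms: tert-butyl hydroperoxide, CC(C)(C)OO
Why: SeO2 allylic hydroxylation (ene reaction then [2,3]-sigmatropic shift) attacks the ring CH2 next to the methyl-bearing alkene carbon and replaces its pseudo-axial hydrogen, which lies cis to the pseudo-axial tertiary OH (isopropyl equatorial), so the new carbinol is set cis to the bought centre.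

Step 2
Reactants: 2 (1R,5R)-2-methyl-5-(propan-2-yl)cyclohex-2-ene-1,5-diol
Product: 3 acetonide of 2 [3,3,6-trimethyl-1-(propan-2-yl)-2,4-dioxabicyclo[3.3.1]non-6-ene]
Conditions: Me2C(OMe)2, PPTS (cat.), CH2Cl2, 25 °C
Reagents that add atoms: 2,2-dimethoxypropane, COC(C)(C)OC
Why: Acid-catalysed transacetalisation that only the cis-1,3-diol can undergo; the bridge protects the tertiary alcohol against β-elimination in step 3 and later shields the β face of ring A.

Step 3
Reactants: 3 acetonide of 2
Product: 5 3,3,7-trimethyl-5-(propan-2-yl)-2,4-dioxabicyclo[3.2.1]oct-6-ene-6-carbaldehyde (ring-A enal; both ring oxygens β), via keto-aldehyde 4 (not isolated)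
Conditions: O3, CH2Cl2, −78 °C; Me2S; then Bn2NH2+ CF3CO2− (cat.), PhMe, 50 °C
Reagents that add atoms: ozone, [O-][O+]=O
Why: Ozonolysis followed by amine-salt-catalysed intramolecular aldol condensation (aldehyde enamine onto the methyl ketone, five-membered ring) contracts the ring to the cyclopentene carbaldehyde without touching a stereocentre.

Step 4
Reactants: 5 ring-A enal and 6 (E)-crotylboronic acid pinacol ester
Product: 7 1-(ring-A alkenyl)-2-methylbut-3-en-1-ol (epimer mixture)
Conditions: 6 (1.5 equiv), PhMe, 60 °C; aq. NaHCO3 work-up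
Reagents that add atoms: none
Why: Allylboration (γ-selective crotylation through a six-membered transition state) puts the methyl on the carbon that becomes C8; both new stereocentres are erased in steps 5–8, so their ratio does not matter.

Step 5
Reactants: 7 1-(ring-A alkenyl)-2-methylbut-3-en-1-ol
Product: 8 1-(ring-A alkenyl)-2-methylbut-3-en-1-one
Conditions: Dess–Martin periodinane, pyridine, CH2Cl2, 0 → 25 °C
Reagents that add atoms: none
Why: Dess–Martin oxidation of the secondary alcohol under buffered conditions; any drift of the β,γ-alkene into conjugation is harmless because both isomers give the same dienolate in step 6.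

Step 6
Reactants: 8 1-(ring-A alkenyl)-2-methylbut-3-en-1-one
Product: 9 1-(ring-A alkenyl)-1-(tert-butyldimethylsilyloxy)-2-methylbuta-1,3-diene (E/Z mixture)
Conditions: KN(SiMe3)2, THF, −78 °C; t-BuMe2SiCl, DMPU, −78 → 0 °C
Reagents that add atoms: tert-butyl(chloro)dimethylsilane, CC(C)(C)[Si](C)(C)Cl
Why: Kinetic deprotonation at the doubly activated C8–H and O-silylation (silyl dienol ether formation) without a Lewis acid that could open the acetonide; the enol ether geometry is irrelevant.

Step 7
Reactants: 9 silyl dienol ether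
Product: 10 1-(ring-A alkenyl)-1-(tert-butyldimethylsilyloxy)-2-methyl-2-vinylcyclopropane (diastereomer mixture)
Conditions: Zn(Ag), CH2I2, Et2O, 35 °C; pyridine quench
Reagents that add atoms: diiodomethane, ICI
Why: Simmons–Smith (Conia) cyclopropanation, in which the electrophilic zinc carbenoid takes the most electron-rich double bond, the silyl enol ether, adding C7 between C6 and C8; the cyclopropane configuration is irrelevant for step 8.

Step 8
Reactants: 10 alkenyl siloxycyclopropane
Product: 13 2β,4β-dihydroxydauc-8-en-6-one, via allyl radical 11 (not isolated), via acetonide ketone 12 (not isolated)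
Conditions: 9-mesityl-10-methylacridinium tetrafluoroborate (5 mol %), (PhS)2 (10 mol %), 2,6-lutidine, MeCN/MeOH 9:1, 450 nm LEDs, 25 °C; then AcOH/H2O 4:1, 40 °C (same flask)
Reagents that add atoms: none
Why: Proposed new method: the excited acridinium oxidises the electron-rich alkenyl siloxycyclopropane to a radical cation that breaks its most substituted bond C6–C8 (oxocarbenium at C6, tertiary allylic radical at C8), methanol takes the silyl group to leave enone-tethered allyl radical 11, whose unhindered primary terminus C10 adds 7-endo to the enone β-carbon C1 (5-endo closure from C8 and 6-exo attack at C5 are disfavoured) on the α face anti to the acetonide bridge, and the α-keto radical takes a hydrogen atom from thiophenol, which the acridine radical regenerates, so the step is redox-neutral, needs no cis-divinyl geometry and sets the C1 quaternary centre, the C6 ketone and the C8=C9 alkene at once; aqueous acetic acid then removes the acetonide and lets the epimerisable C5 settle in the trans ring fusion (C6 away from the isopropyl group and hydrogen-bonded to 4-OH); the closest known reaction types are the oxidative or photocatalytic ring opening of cyclopropanol derivatives to β-keto radicals with Giese trapping and the alkoxy-radical β-scission / endo-cyclisation ring expansion of 1-alkenylcycloalkanols, and the step is the radical counterpart of the divinylcyclopropane–cycloheptadiene rearrangement.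

Step 9
Reactants: 13 2β,4β-dihydroxydauc-8-en-6-one
Product: 14 dauc-8-ene-2β,4β,6α-triol
Conditions: Me4NBH(OAc)3, MeCN/AcOH 1:1, −30 °C
Reagents that add atoms: none
Why: Hydroxyl-directed (Evans–Saksena) reduction, in which the borohydride bound to the 4β-oxygen delivers hydride to the inner face of the C6 carbonyl that it overhangs, giving the equatorial 6α-alcohol (H6 trans to H5), which is also the more stable epimer; the non-conjugated alkene is untouched.

Step 10
Reactants: 14 dauc-8-ene-2β,4β,6α-triol and 15 3,4-dimethoxybenzoyl chloride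
Product: 16 6α-(3,4-dimethoxybenzoyloxy)dauc-8-ene-2β,4β-diol
Conditions: 15 (1.1 equiv), pyridine, DMAP (cat.), CH2Cl2, −10 °C
Reagents that add atoms: none
Why: Chemoselective acylation of the outward-pointing equatorial 6α-OH; the 2β-OH is neopentyl, cis to the angular methyl and hydrogen-bonded to 4-OH on the crowded β face, and the tertiary 4-OH is inert.

Step 11
Reactants: 16 6α-(3,4-dimethoxybenzoyloxy)dauc-8-ene-2β,4β-diol
Product: 17 6α-(3,4-dimethoxybenzoyloxy)-4β-hydroxydauc-8-en-2-one
Conditions: Dess–Martin periodinane, pyridine, CH2Cl2, 0 °C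
Reagents that add atoms: none
Why: Dess–Martin oxidation of the only secondary alcohol left removes the 2β configuration, which served solely as the face-blocking element, under conditions too mild to dehydrate the β-hydroxy ketone.

Step 12
Reactants: 17 6α-(3,4-dimethoxybenzoyloxy)-4β-hydroxydauc-8-en-2-one
Product: 18 6α-(3,4-dimethoxybenzoyloxy)dauc-8-ene-2α,4β-diol
Conditions: Me4NBH(OAc)3, MeCN/AcOH 1:1, −30 → 0 °C
Reagents that add atoms: none
Why: Hydroxyl-directed (Evans–Saksena) reduction again: hydride comes from the 4β-oxygen onto the β face of the C2 ketone and gives the 1,3-anti diol, that is the 2α-alcohol, while the aryl ester survives.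

Step 13
Reactants: 18 6α-(3,4-dimethoxybenzoyloxy)dauc-8-ene-2α,4β-diol
Product: 19 2α-acetoxy-6α-(3,4-dimethoxybenzoyloxy)dauc-8-en-4β-ol
Conditions: Ac2O, pyridine, DMAP (cat.), 25 °C
Reagents that add atoms: acetic anhydride, CC(=O)OC(C)=O
Why: DMAP-catalysed acetylation of the secondary 2α-OH; the hindered tertiary 4β-OH does not react under these conditions.

Step 14
Reactants: 19 2α-acetoxy-6α-(3,4-dimethoxybenzoyloxy)dauc-8-en-4β-ol
Product: 20 2α-acetoxy-8α,9α-epoxy-6α-(3,4-dimethoxybenzoyloxy)daucan-4β-ol (target, CNP0330776.2)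
Conditions: mCPBA, NaHCO3, CH2Cl2, 0 °C
Reagents that add atoms: 3-chloroperoxybenzoic acid, OOC(=O)c1cccc(Cl)c1
Why: Prilezhaev epoxidation of the only alkene from the α face, because the axial angular methyl on C1 shields the β face while the equatorial 6α-ester points away from the ring.

## Compound list

1 | (S)-(+)-terpinen-4-ol [(1S)-4-methyl-1-(propan-2-yl)cyclohex-3-en-1-ol] | CC1=CC[C@](O)(C(C)C)CC1 | starting material
2 | (1R,5R)-2-methyl-5-(propan-2-yl)cyclohex-2-ene-1,5-diol (cis-diol) | CC1=CC[C@](O)(C(C)C)C[C@H]1O | intermediate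
3 | acetonide of 2: 3,3,6-trimethyl-1-(propan-2-yl)-2,4-dioxabicyclo[3.3.1]non-6-ene (configuration as in 2) | CC1=CC[C@]2(C(C)C)C[C@H]1OC(C)(C)O2 | intermediate
4 | keto-aldehyde: cis-6-acetyl-2,2-dimethyl-4-(2-oxoethyl)-4-(propan-2-yl)-1,3-dioxane (configuration as in 3) | CC(=O)[C@H]1C[C@](CC=O)(C(C)C)OC(C)(C)O1 | intermediate
5 | ring-A enal: 3,3,7-trimethyl-5-(propan-2-yl)-2,4-dioxabicyclo[3.2.1]oct-6-ene-6-carbaldehyde (C2 and C4 oxygens β, isopropyl α) | CC1=C(C=O)[C@]2(C(C)C)C[C@H]1OC(C)(C)O2 | intermediate
6 | (E)-crotylboronic acid pinacol ester | C/C=C/CB1OC(C)(C)C(C)(C)O1 | starting material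
7 | 1-(ring-A alkenyl)-2-methylbut-3-en-1-ol (epimers at the two new centres) | CC1=C(C(O)C(C)C=C)[C@]2(C(C)C)C[C@H]1OC(C)(C)O2 | intermediate
8 | 1-(ring-A alkenyl)-2-methylbut-3-en-1-one | CC1=C(C(=O)C(C)C=C)[C@]2(C(C)C)C[C@H]1OC(C)(C)O2 | intermediate
9 | 1-(ring-A alkenyl)-1-(tert-butyldimethylsilyloxy)-2-methylbuta-1,3-diene (E/Z mixture) | CC1=C(C(O[Si](C)(C)C(C)(C)C)=C(C)C=C)[C@]2(C(C)C)C[C@H]1OC(C)(C)O2 | intermediate
10 | 1-(ring-A alkenyl)-1-(tert-butyldimethylsilyloxy)-2-methyl-2-vinylcyclopropane (cyclopropane diastereomers) | CC1=C(C2(O[Si](C)(C)C(C)(C)C)CC2(C)C=C)[C@]3(C(C)C)C[C@H]1OC(C)(C)O3 | intermediate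
11 | enone-tethered allyl radical: 1-(ring-A alkenyl)-3-methylpent-3-en-1-on-5-yl radical | CC1=C(C(=O)CC(C)=C[CH2])[C@]2(C(C)C)C[C@H]1OC(C)(C)O2 | intermediate
12 | 2β,4β-isopropylidenedioxydauc-8-en-6-one (trans-fused, H5 α) | O=C1CC(C)=CC[C@@]2(C)[C@H]3C[C@@](OC(C)(C)O3)(C(C)C)[C@H]12 | intermediate
13 | 2β,4β-dihydroxydauc-8-en-6-one | O=C1CC(C)=CC[C@@]2(C)[C@H](O)C[C@@](O)(C(C)C)[C@H]12 | intermediate
14 | dauc-8-ene-2β,4β,6α-triol | O[C@H]1CC(C)=CC[C@@]2(C)[C@H](O)C[C@@](O)(C(C)C)[C@H]12 | intermediate
15 | 3,4-dimethoxybenzoyl chloride (veratroyl chloride) | COc1ccc(C(Cl)=O)cc1OC | starting material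
16 | 6α-(3,4-dimethoxybenzoyloxy)dauc-8-ene-2β,4β-diol | COc1ccc(C(=O)O[C@H]2CC(C)=CC[C@@]3(C)[C@H](O)C[C@@](O)(C(C)C)[C@H]23)cc1OC | intermediate
17 | 6α-(3,4-dimethoxybenzoyloxy)-4β-hydroxydauc-8-en-2-one | COc1ccc(C(=O)O[C@H]2CC(C)=CC[C@@]3(C)C(=O)C[C@@](O)(C(C)C)[C@H]23)cc1OC | intermediate
18 | 6α-(3,4-dimethoxybenzoyloxy)dauc-8-ene-2α,4β-diol | COc1ccc(C(=O)O[C@H]2CC(C)=CC[C@@]3(C)[C@@H](O)C[C@@](O)(C(C)C)[C@H]23)cc1OC | intermediate
19 | 2α-acetoxy-6α-(3,4-dimethoxybenzoyloxy)dauc-8-en-4β-ol | COc1ccc(C(=O)O[C@H]2CC(C)=CC[C@@]3(C)[C@@H](OC(C)=O)C[C@@](O)(C(C)C)[C@H]23)cc1OC | intermediate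
20 | 2α-acetoxy-8α,9α-epoxy-6α-(3,4-dimethoxybenzoyloxy)daucan-4β-ol (CNP0330776.2) | COc1ccc(C(=O)O[C@H]2C[C@@]3(C)O[C@H]3C[C@@]3(C)[C@@H](OC(C)=O)C[C@@](O)(C(C)C)[C@H]23)cc1OC | target

## Step count and risk

Total step count: 14. Longest linear sequence: 14 (from 1; compounds 6 and 15 are bought).

Steps most likely to fail:

Step 8 (the proposed photocatalytic ring expansion). The allyl radical may cyclise too slowly or the radical cation may take other paths. The fallback is known chemistry and sets out from 10: heating in xylene at 150 °C in a sealed tube with a trace of 2,6-di-tert-butyl-4-methylphenol brings about the thermal divinylcyclopropane–cycloheptadiene (Cope) rearrangement, the trans cyclopropane first epimerising through the diradical, and gives the silyl enol ether 6-(tert-butyldimethylsilyloxy)-2β,4β-isopropylidenedioxydauca-5,8-diene F1. Treating this with 2 M aqueous HCl in THF cleaves the enol ether and the acetonide and comes back to the route at 13.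

Step 1 (SeO2 hydroxylation). The cis selectivity rests on analogy with related 1-methylcyclohexenes, and over-oxidation is likely. The fallback sets out from 1 and no longer needs a stereoselective C–H oxidation: the SeO2/t-BuOOH oxidation is driven further and MnO2 is added so that both carbinol epimers converge on the enone (5R)-5-hydroxy-2-methyl-5-(propan-2-yl)cyclohex-2-en-1-one F2. Chelation-controlled syn-1,3 reduction (Et2BOMe, NaBH4, THF/MeOH, −78 °C; Narasaka–Prasad) then gives the cis-diol and comes back to the route at 2.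

Step 10 (selective acylation of one of two secondary hydroxyls). If the 2β-OH competes, the fallback replaces intrinsic selectivity by orthogonal protection. It sets out from 13: Et3SiCl and imidazole in DMF silylate the secondary 2β-OH to give 2β-(triethylsilyloxy)-4β-hydroxydauc-8-en-6-one F3. Directed reduction as in step 9 gives 2β-(triethylsilyloxy)dauc-8-ene-4β,6α-diol F4, in which 15 (pyridine, DMAP) can acylate only the 6α-OH, giving 6α-(3,4-dimethoxybenzoyloxy)-2β-(triethylsilyloxy)dauc-8-en-4β-ol F5. HF·pyridine in THF removes the silyl ether and comes back to the route at 16.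

## Further compounds

F1 | step 8 | 6-(tert-butyldimethylsilyloxy)-2β,4β-isopropylidenedioxydauca-5,8-diene | CC(C)(C)[Si](C)(C)OC1=C2[C@]3(C(C)C)C[C@@H](OC(C)(C)O3)[C@]2(C)CC=C(C)C1
F2 | step 1 | (5R)-5-hydroxy-2-methyl-5-(propan-2-yl)cyclohex-2-en-1-one | CC1=CC[C@](O)(C(C)C)CC1=O
F3 | step 10 | 2β-(triethylsilyloxy)-4β-hydroxydauc-8-en-6-one | O=C1CC(C)=CC[C@@]2(C)[C@H](O[Si](CC)(CC)CC)C[C@@](O)(C(C)C)[C@H]12
F4 | step 10 | 2β-(triethylsilyloxy)dauc-8-ene-4β,6α-diol | O[C@H]1CC(C)=CC[C@@]2(C)[C@H](O[Si](CC)(CC)CC)C[C@@](O)(C(C)C)[C@H]12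
F5 | step 10 | 6α-(3,4-dimethoxybenzoyloxy)-2β-(triethylsilyloxy)dauc-8-en-4β-ol | COc1ccc(C(=O)O[C@H]2CC(C)=CC[C@@]3(C)[C@H](O[Si](CC)(CC)CC)C[C@@](O)(C(C)C)[C@H]23)cc1OC
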